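**Plan**
1. The retrosynthesis cuts both bonds that join the dihydropyranone ring to the arene, O1–C8a and C4–C4a, in one operation. The four remaining ring atoms O1–C2–C3–C4(=O) are then a β-lactone, (S)-4-(4-methoxyphenyl)oxetan-2-one, and the arene is 3,4,5,6-tetramethoxybenzyne.
2. Two features make this possible. The benzo ring carries four contiguous OMe groups (C5–C8), so the aryne C4a≡C8a is C2v-symmetric and insertion has no regiochemical choice. O1 and C4(=O) are linked through C2–C3, which is exactly an oxetan-2-one.
3. The lactone is cut at its acyl C–O bond to the β-hydroxy acid and on to the commercial β-keto ester. The aryne precursor (an o-silylaryl triflate) is traced to 1,2,3,4-tetramethoxybenzene.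
4. Forward: the arene branch (hydroxylation, bromination, retro-Brook/triflation) and the lactone branch (asymmetric transfer hydrogenation, saponification, lactonization) converge in a two-atom ring expansion, four-membered to six-membered, that gives the target directly.
5. Stereochemistry: C2 is set by catalyst control in the transfer hydrogenation and carried through with retention, because the C2–O1 bond is not broken afterwards.

Key step: step 7

Assumption: 1,2,3,4-tetramethoxybenzene and ethyl 3-(4-methoxyphenyl)-3-oxopropanoate are taken as commercial; flavanone numbering (O1, C2, C3, C4, C4a, C5–C8, C8a) is used throughout.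

**Route**

Step 1
Reactants: 1 1,2,3,4-tetramethoxybenzene
Product: 4 2,3,4,5-tetramethoxyphenol, via aryllithium 2 (not isolated), via dimethyl arylboronate 3 (not isolated)
Conditions: n-BuLi, TMEDA, THF, 0 °C; B(OMe)3, −78 °C → rt; AcOH, 30% H2O2, 0 °C → rt
Reagents that add atoms: hydrogen peroxide, OO (n-butyllithium, [Li]CCCC, and trimethyl borate, COB(OC)OC, leave atoms only in 2 and 3)
Why: Directed ortho-metalation next to a methoxy group (the two free positions are equivalent), borylation and oxidative C–B to C–O shift form the standard arene hydroxylation sequence.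

Step 2
Reactants: 4 2,3,4,5-tetramethoxyphenol
Product: 5 2-bromo-3,4,5,6-tetramethoxyphenol
Conditions: NBS, CH2Cl2, −40 → 0 °C, dark
Reagents that add atoms: N-bromosuccinimide, O=C1CCC(=O)N1Br
Why: Electrophilic aromatic bromination at the only unsubstituted ring position, ortho to the hydroxyl; low temperature and exclusion of water should hold back oxidation to a quinone.

Step 3
Reactants: 5 2-bromo-3,4,5,6-tetramethoxyphenol
Product: 8 2,3,4,5-tetramethoxy-6-(trimethylsilyl)phenyl trifluoromethanesulfonate, via aryl trimethylsilyl ether 6 (not isolated), via lithium 2-silylphenoxide 7 (not isolated)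
Conditions: HMDS, THF, reflux, then evaporation; n-BuLi, THF, −100 → −78 °C; Tf2O, −100 → −78 °C
Reagents that add atoms: hexamethyldisilazane, C[Si](C)(C)N[Si](C)(C)C; trifluoromethanesulfonic anhydride, O=S(=O)(OS(=O)(=O)C(F)(F)F)C(F)(F)F (n-butyllithium, [Li]CCCC, leaves lithium only in 7)
Why: O-silylation, bromine–lithium exchange, anionic 1,3 O→C silyl migration (retro-Brook rearrangement) and O-triflation of the phenoxide are the standard one-flask preparation of o-(trimethylsilyl)aryl triflates from o-bromophenols.

Step 4
Reactants: 9 ethyl 3-(4-methoxyphenyl)-3-oxopropanoate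
Product: 10 ethyl (3S)-3-hydroxy-3-(4-methoxyphenyl)propanoate
Conditions: RuCl[(S,S)-TsDPEN](p-cymene) (1 mol %), HCO2H–Et3N (5:2), 30 °C
Reagents that add atoms: none
Why: Noyori asymmetric transfer hydrogenation of an aryl ketone, in which the CH/π contact between the η6-arene of the catalyst and the substrate aryl group fixes the carbonyl face, so the (S,S)-catalyst should give the (S)-carbinol (O > aryl > CH2 > H), the stereocentre that becomes C2.

Step 5
Reactants: 10 ethyl (3S)-3-hydroxy-3-(4-methoxyphenyl)propanoate
Product: 11 (3S)-3-hydroxy-3-(4-methoxyphenyl)propanoic acid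
Conditions: LiOH·H2O, THF–H2O (3:1), 0 °C; cold 1 M HCl to pH 3–4
Reagents that add atoms: lithium hydroxide, [Li+].[OH-]
Why: Ester saponification that does not touch the stereocentre; low temperature and mild acidification should prevent dehydration through the p-methoxybenzylic position.

Step 6
Reactants: 11 (3S)-3-hydroxy-3-(4-methoxyphenyl)propanoic acid
Product: 12 (4S)-4-(4-methoxyphenyl)oxetan-2-one
Conditions: PhSO2Cl, pyridine, 0–4 °C; cold aqueous work-up, used without chromatography and stored cold
Reagents that add atoms: none
Why: Carboxyl activation as the mixed carboxylic–sulfonic anhydride and 4-exo-trig attack of the β-hydroxyl (β-lactonization by carboxyl activation) leave the C–O bond at the stereocentre intact, so the S configuration is retained.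

Step 7
Reactants: 12 (4S)-4-(4-methoxyphenyl)oxetan-2-one; 8 2,3,4,5-tetramethoxy-6-(trimethylsilyl)phenyl trifluoromethanesulfonate
Product: 14 (2S)-5,6,7,8,4'-pentamethoxyflavanone, via tetramethoxybenzyne 13 (not isolated)
Conditions: CsF, MeCN, 0 °C → rt, 8 (1.5 equiv) added slowly
Reagents that add atoms: none
Why: Proposed new method: fluoride-induced 1,2-elimination of 8 gives the C2v-symmetric aryne 13, whose two reactive carbons are equivalent, so the σ-insertion can give only one constitution. The ring oxygen of 12 (ether-like, because ester resonance is weak in the strained ring) should add to 13; the ortho aryl anion then attacks the adjacent acyl carbon (4-exo-trig) and the resulting benzo-fused 1-oxoniabicyclo[2.2.0]hexane alkoxide fragments at its central acyl–O bond, releasing the four-ring strain, while a fluoride-relay variant (F− opens the lactone to a β-alkoxy acyl fluoride, the alkoxide adds to 13 and the aryl anion closes 6-exo-trig on the acyl fluoride) would lead to the same product. The closest known reaction types are aryne insertion into the N–C(O) bond of β-lactams and cyclic ureas and into the C(O)–O bond of carboxylic acids; insertion into a lactone C(O)–O bond has not been shown. The six-membered ring is thus closed by intramolecular acylation of the aryl anion, a formal two-atom expansion of the oxetanone that forms O1–C8a and C4–C4a. No new stereocentre is formed, and since the C2–O1 bond is not broken in either pathway, (S)-12 should give (2S)-14 with retention. The step needs attack through the ring oxygen and not the carbonyl oxygen (whose [2+2] adduct could ionize the p-methoxybenzylic C–O bond) and survival of the base-sensitive lactone and flavanone; the symmetric aryne and the lactone strain serve the first, and the aprotic medium, low temperature and slow aryne release are meant to serve the second.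

**Compound list**
1 | 1,2,3,4-tetramethoxybenzene | COc1ccc(OC)c(OC)c1OC | starting material
2 | (2,3,4,5-tetramethoxyphenyl)lithium | [Li]c1cc(OC)c(OC)c(OC)c1OC | intermediate (not isolated)
3 | dimethyl (2,3,4,5-tetramethoxyphenyl)boronate | COB(OC)c1cc(OC)c(OC)c(OC)c1OC | intermediate (not isolated)
4 | 2,3,4,5-tetramethoxyphenol | COc1cc(O)c(OC)c(OC)c1OC | intermediate
5 | 2-bromo-3,4,5,6-tetramethoxyphenol | COc1c(Br)c(O)c(OC)c(OC)c1OC | intermediate
6 | (2-bromo-3,4,5,6-tetramethoxyphenoxy)trimethylsilane | COc1c(Br)c(O[Si](C)(C)C)c(OC)c(OC)c1OC | intermediate (not isolated)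
7 | lithium 2,3,4,5-tetramethoxy-6-(trimethylsilyl)phenoxide | [Li+].COc1c([Si](C)(C)C)c([O-])c(OC)c(OC)c1OC | intermediate (not isolated)
8 | 2,3,4,5-tetramethoxy-6-(trimethylsilyl)phenyl trifluoromethanesulfonate | COc1c([Si](C)(C)C)c(OS(=O)(=O)C(F)(F)F)c(OC)c(OC)c1OC | intermediate
9 | ethyl 3-(4-methoxyphenyl)-3-oxopropanoate | CCOC(=O)CC(=O)c1ccc(OC)cc1 | starting material
10 | ethyl (3S)-3-hydroxy-3-(4-methoxyphenyl)propanoate | COc1ccc([C@@H](O)CC(=O)OCC)cc1 | intermediate
11 | (3S)-3-hydroxy-3-(4-methoxyphenyl)propanoic acid | COc1ccc([C@@H](O)CC(=O)O)cc1 | intermediate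
12 | (4S)-4-(4-methoxyphenyl)oxetan-2-one | COc1ccc([C@@H]2CC(=O)O2)cc1 | intermediate
13 | 3,4,5,6-tetramethoxybenzyne (1,2-didehydro-3,4,5,6-tetramethoxybenzene) | COC1=C(OC)C(OC)=C(OC)C#C1 | intermediate (not isolated)
14 | (2S)-5,6,7,8,4'-pentamethoxyflavanone | COc1ccc([C@@H]2CC(=O)c3c(OC)c(OC)c(OC)c(OC)c3O2)cc1 | target

**Totals**
Total step count: 7. Longest linear sequence: 4 steps (steps 1, 2, 3, 7; the lactone branch, steps 4, 5, 6, 7, is equally long).

**Steps most likely to fail**

1. Step 7 (proposed new method).
   - What may go wrong: the weakly nucleophilic lactone oxygen may fail to capture the aryne, which is then lost to self-reaction or solvent. Capture through the carbonyl oxygen may be followed by ionization of the p-methoxybenzylic C–O bond and loss of configuration. The lactone may fragment with decarboxylation. Fluoride may cause E1cB opening of the lactone or the flavanone, with achiral re-closure and erosion of enantiopurity.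
   - Fallback with known chemistry, setting out from 4 and returning at 14: Friedel–Crafts acetylation of 4 at its only free position (Ac2O, BF3·OEt2) should give 1-(2-hydroxy-3,4,5,6-tetramethoxyphenyl)ethan-1-one F1. Condensation with DMF dimethyl acetal gives (E)-3-(dimethylamino)-1-(2-hydroxy-3,4,5,6-tetramethoxyphenyl)prop-2-en-1-one F2. Acid (HCl, CH2Cl2) closes it to 5,6,7,8-tetramethoxy-4H-chromen-4-one F3. Pd(OCOCF3)2/t-BuPyOX-catalysed asymmetric conjugate addition of 4-methoxyphenylboronic acid to F3 (NH4PF6, H2O, ClCH2CH2Cl, 60 °C), with the ligand enantiomer that leads to the 2S series, then gives 14.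

2. Step 6.
   - What may go wrong: ionization at the p-methoxybenzylic carbon during activation or isolation, giving dehydration to the cinnamic acid, decarboxylative fragmentation of the lactone to the styrene, or partial racemization.
   - Fallback that avoids the lactone, setting out from 9 and returning at 14: reduction of 9 with the enantiomeric catalyst RuCl[(R,R)-TsDPEN](p-cymene) gives ethyl (3R)-3-hydroxy-3-(4-methoxyphenyl)propanoate F4. Silylation (TBSCl, imidazole, DMF) gives ethyl (3R)-3-(tert-butyldimethylsilyloxy)-3-(4-methoxyphenyl)propanoate F5. Saponification (LiOH, THF–H2O) gives (3R)-3-(tert-butyldimethylsilyloxy)-3-(4-methoxyphenyl)propanoic acid F6. The known aryne insertion into the C(O)–O bond of a carboxylic acid (8, CsF, THF, heat; O-arylation, then O→C acyl shift) gives (3R)-3-(tert-butyldimethylsilyloxy)-1-(2-hydroxy-3,4,5,6-tetramethoxyphenyl)-3-(4-methoxyphenyl)propan-1-one F7. Desilylation (HF·pyridine, THF) gives (3R)-3-hydroxy-1-(2-hydroxy-3,4,5,6-tetramethoxyphenyl)-3-(4-methoxyphenyl)propan-1-one F8. Mitsunobu cyclization (PPh3, DIAD, THF, 0 °C) closes the ring with inversion at the carbinol carbon to give 14.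

3. Step 2.
   - What may go wrong: oxidation of the very electron-rich phenol (oxidative demethylation to a methoxy-p-benzoquinone) instead of ring bromination.
   - Fallback that replaces halogenation and retro-Brook migration by directed ortho-metalation, setting out from 4 and returning at 8: carbamoylation (i-PrNCO, Et3N, CH2Cl2) gives 2,3,4,5-tetramethoxyphenyl N-isopropylcarbamate F9. N-silylation and carbamate-directed ortho-lithiation with silyl quench (TMSOTf, TMEDA, Et2O; n-BuLi, −78 °C; TMSCl) gives 2,3,4,5-tetramethoxy-6-(trimethylsilyl)phenyl N-isopropylcarbamate F10. One-flask carbamate cleavage and triflation (DBU, Et2NH, MeCN, 40 °C; PhNTf2) gives 8.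

**Further compounds**
F1 | step 7 | 1-(2-hydroxy-3,4,5,6-tetramethoxyphenyl)ethan-1-one | CC(=O)c1c(O)c(OC)c(OC)c(OC)c1OC
F2 | step 7 | (E)-3-(dimethylamino)-1-(2-hydroxy-3,4,5,6-tetramethoxyphenyl)prop-2-en-1-one | CN(C)/C=C/C(=O)c1c(O)c(OC)c(OC)c(OC)c1OC
F3 | step 7 | 5,6,7,8-tetramethoxy-4H-chromen-4-one | COc1c(OC)c(OC)c2occc(=O)c2c1OC
F4 | step 6 | ethyl (3R)-3-hydroxy-3-(4-methoxyphenyl)propanoate | COc1ccc([C@H](O)CC(=O)OCC)cc1
F5 | step 6 | ethyl (3R)-3-(tert-butyldimethylsilyloxy)-3-(4-methoxyphenyl)propanoate | COc1ccc([C@H](O[Si](C)(C)C(C)(C)C)CC(=O)OCC)cc1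
F6 | step 6 | (3R)-3-(tert-butyldimethylsilyloxy)-3-(4-methoxyphenyl)propanoic acid | COc1ccc([C@H](O[Si](C)(C)C(C)(C)C)CC(=O)O)cc1
F7 | step 6 | (3R)-3-(tert-butyldimethylsilyloxy)-1-(2-hydroxy-3,4,5,6-tetramethoxyphenyl)-3-(4-methoxyphenyl)propan-1-one | COc1ccc([C@H](O[Si](C)(C)C(C)(C)C)CC(=O)c2c(O)c(OC)c(OC)c(OC)c2OC)cc1
F8 | step 6 | (3R)-3-hydroxy-1-(2-hydroxy-3,4,5,6-tetramethoxyphenyl)-3-(4-methoxyphenyl)propan-1-one | COc1ccc([C@H](O)CC(=O)c2c(O)c(OC)c(OC)c(OC)c2OC)cc1
F9 | step 2 | 2,3,4,5-tetramethoxyphenyl N-isopropylcarbamate | COc1cc(OC(=O)NC(C)C)c(OC)c(OC)c1OC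
F10 | step 2 | 2,3,4,5-tetramethoxy-6-(trimethylsilyl)phenyl N-isopropylcarbamate | COc1c([Si](C)(C)C)c(OC(=O)NC(C)C)c(OC)c(OC)c1OC
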